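**Assumption:** (4R,6R)-actinol (1) and (E)-4,4-dimethoxybut-2-enal (9) are taken as catalogue compounds. Chain numbering below follows the target name (C1 = CH2OH carbon, C15 = alkyne carbon on the ring). Steps 7–9 are run under argon in dim light. The route is a paper proposal and has not been run.

## Retrosynthetic overview

1. Target 20 ⇐ one hydride operation on the C27 pivalate methyl ester 19 (ester → CH2OH and pivalate off together).
2. 19 ⇐ C10=C11 Wittig between the C15 ring/enyne tributylphosphonium salt 8 and the C12 trienal ester 17.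
3. 17 ⇐ formyl-ylide Wittig (C8=C9) on dienal ester 15 ⇐ Johnson–Claisen [3,3] rearrangement of bis-allylic alcohol 11, which makes the C2–C3 bond and the E C4=C5 olefin; 11 ⇐ isopropenylMgBr + 9.
4. 8 ⇐ Sonogashira coupling of enol triflate 4 with (E)-3-methylpent-2-en-4-yn-1-ol 5; 4 ⇐ actinol 1.
5. Rings: the single carbocycle and its carbinol stereocentre come in intact with 1; no ring is formed in the route.

## Route

Step 1
Reactants: 1 (4R,6R)-4-hydroxy-2,2,6-trimethylcyclohexan-1-one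
Product: 2 (1R,5R)-3,3,5-trimethyl-4-oxocyclohexyl pivalate
Conditions: PivCl, pyridine, DMAP (cat.), CH2Cl2, 0 °C → rt
Reagents that add atoms: pivaloyl chloride, CC(C)(C)C(Cl)=O
Why: DMAP-catalysed acylation of the secondary alcohol gives an ester without α-hydrogens that tolerates the enolate chemistry of step 2 and is removed by the final hydride step, with no stereocentre touched.

Step 2
Reactants: 2 (1R,5R)-3,3,5-trimethyl-4-oxocyclohexyl pivalate
Product: 4 (1R)-3,5,5-trimethyl-4-(trifluoromethylsulfonyloxy)cyclohex-3-en-1-yl pivalate, via lithium enolate 3 (not isolated)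
Conditions: LDA, THF, −78 °C; then PhNTf2, −78 °C → rt; aq. work-up
Reagents that add atoms: N-phenylbis(trifluoromethanesulfonimide), O=S(=O)(N(c1ccccc1)S(=O)(=O)C(F)(F)F)C(F)(F)F
Why: The ketone has only one enolisable α-position (the other is quaternary), so enolate O-triflation gives a single tetrasubstituted enol triflate; the methyl-bearing centre is erased on purpose and the carbinol centre is untouched.

Step 3
Reactants: 4 (1R)-3,5,5-trimethyl-4-(trifluoromethylsulfonyloxy)cyclohex-3-en-1-yl pivalate; 5 (E)-3-methylpent-2-en-4-yn-1-ol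
Product: 6 (1R)-4-[(E)-5-hydroxy-3-methylpent-3-en-1-yn-1-yl]-3,5,5-trimethylcyclohex-3-en-1-yl pivalate
Conditions: Pd(PPh3)4 (5 mol %), CuI (10 mol %), Et3N, DMF, 60 °C, degassed
Reagents that add atoms: none
Why: Sonogashira coupling of the vinyl triflate with the terminal alkyne forms the ring C(sp2)–C(sp) bond directly, with the free allylic alcohol and pivalate as spectators and the E geometry of 5 carried through.

Step 4
Reactants: 6 (1R)-4-[(E)-5-hydroxy-3-methylpent-3-en-1-yn-1-yl]-3,5,5-trimethylcyclohex-3-en-1-yl pivalate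
Product: 8 tributyl{(E)-3-methyl-5-[(4R)-2,6,6-trimethyl-4-(pivaloyloxy)cyclohex-1-en-1-yl]pent-2-en-4-yn-1-yl}phosphonium bromide, via allylic bromide 7 (not isolated)
Conditions: PBr3 (0.4 equiv), pyridine (cat.), Et2O, −20 → 0 °C; cold NaHCO3 wash, dry; then PBu3, rt
Reagents that add atoms: phosphorus tribromide, BrP(Br)Br; tributylphosphine, CCCCP(CCCC)CCCC
Why: Bromination of the primary allylic alcohol followed by SN2 quaternisation of the trialkylphosphine gives the Wittig salt without disturbing the trisubstituted olefin.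

Step 5
Reactants: 9 (E)-4,4-dimethoxybut-2-enal; 10 isopropenylmagnesium bromide
Product: 11 (4E)-6,6-dimethoxy-2-methylhexa-1,4-dien-3-ol (racemic)
Conditions: THF, −78 → 0 °C; sat. aq. NH4Cl
Reagents that add atoms: none
Why: Grignard 1,2-addition to the enal carbonyl gives the bis-allylic alcohol; its carbinol centre is racemic and is consumed in step 6.

Step 6
Reactants: 11 (4E)-6,6-dimethoxy-2-methylhexa-1,4-dien-3-ol; 12 trimethyl orthoacetate
Product: 15 methyl (4E,6E)-4-methyl-8-oxoocta-4,6-dienoate, via ketene acetal 13 (not isolated), via dimethyl acetal ester 14 (not isolated)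
Conditions: 12 (6 equiv), EtCO2H (5 mol %), 110 °C, MeOH distilled off; evaporate; then 1 M HCl, THF, rt
Reagents that add atoms: water, O
Why: Johnson–Claisen [3,3]-sigmatropic rearrangement through the unsubstituted isopropenyl terminus, in a chair transition state with the alkenyl substituent equatorial, forms the CH2–CH2 bond and the E-trisubstituted olefin, and dilute acid then unmasks the conjugated aldehyde.

Step 7
Reactants: 15 methyl (4E,6E)-4-methyl-8-oxoocta-4,6-dienoate; 16 2-(triphenylphosphoranylidene)propanal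
Product: 17 methyl (4E,6E,8E)-4,9-dimethyl-10-oxodeca-4,6,8-trienoate
Conditions: toluene, 90 °C
Reagents that add atoms: none
Why: Wittig olefination with the stabilised formyl ylide is E-selective and stops after one homologation because the α-methyl enal product is much less electrophilic than 15.

Step 8
Reactants: 8 tributyl{(E)-3-methyl-5-[(4R)-2,6,6-trimethyl-4-(pivaloyloxy)cyclohex-1-en-1-yl]pent-2-en-4-yn-1-yl}phosphonium bromide; 17 methyl (4E,6E,8E)-4,9-dimethyl-10-oxodeca-4,6,8-trienoate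
Product: 19 methyl (4E,6E,8E,10E,12E)-4,9,13-trimethyl-15-[(4R)-2,6,6-trimethyl-4-(pivaloyloxy)cyclohex-1-en-1-yl]pentadeca-4,6,8,10,12-pentaen-14-ynoate, via phosphorus ylide 18 (not isolated)
Conditions: NaHMDS (1.0 equiv), THF, −78 °C; then 17, −78 → 0 °C
Reagents that add atoms: none
Why: Wittig olefination with an allylic trialkylphosphonium ylide gives predominantly the E-diene at C10=C11 at low temperature, which preserves the E C12=C13 olefin, the methyl ester and the pivalate.

Step 9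
Reactants: 19 methyl (4E,6E,8E,10E,12E)-4,9,13-trimethyl-15-[(4R)-2,6,6-trimethyl-4-(pivaloyloxy)cyclohex-1-en-1-yl]pentadeca-4,6,8,10,12-pentaen-14-ynoate
Product: 20 (4E,6E,8E,10E,12E)-15-[(4R)-4-hydroxy-2,6,6-trimethylcyclohex-1-en-1-yl]-4,9,13-trimethylpentadeca-4,6,8,10,12-pentaen-14-yn-1-ol
Conditions: DIBAL-H (5 equiv), CH2Cl2, −78 → 0 °C; Rochelle salt work-up
Reagents that add atoms: none
Why: Excess DIBAL-H reduces the methyl ester to the primary alcohol and reductively cleaves the pivalate in one operation, leaving the enyne-pentaene and the carbinol stereocentre untouched.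

## Compound list

1 | (4R,6R)-4-hydroxy-2,2,6-trimethylcyclohexan-1-one (actinol) | O=C1C(C)(C)C[C@H](O)C[C@H]1C | starting material
2 | (1R,5R)-3,3,5-trimethyl-4-oxocyclohexyl pivalate | O=C1C(C)(C)C[C@H](OC(=O)C(C)(C)C)C[C@H]1C | intermediate
3 | lithium enolate of 2 | [Li]OC1=C(C)C[C@@H](OC(=O)C(C)(C)C)CC1(C)C | intermediate (not isolated)
4 | (1R)-3,5,5-trimethyl-4-(trifluoromethylsulfonyloxy)cyclohex-3-en-1-yl pivalate | CC1=C(OS(=O)(=O)C(F)(F)F)C(C)(C)C[C@H](OC(=O)C(C)(C)C)C1 | intermediate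
5 | (E)-3-methylpent-2-en-4-yn-1-ol | C#C/C(C)=C/CO | starting material
6 | (1R)-4-[(E)-5-hydroxy-3-methylpent-3-en-1-yn-1-yl]-3,5,5-trimethylcyclohex-3-en-1-yl pivalate | CC1=C(C#C/C(C)=C/CO)C(C)(C)C[C@H](OC(=O)C(C)(C)C)C1 | intermediate
7 | (1R)-4-[(E)-5-bromo-3-methylpent-3-en-1-yn-1-yl]-3,5,5-trimethylcyclohex-3-en-1-yl pivalate | CC1=C(C#C/C(C)=C/CBr)C(C)(C)C[C@H](OC(=O)C(C)(C)C)C1 | intermediate (not isolated)
8 | tributyl{(E)-3-methyl-5-[(4R)-2,6,6-trimethyl-4-(pivaloyloxy)cyclohex-1-en-1-yl]pent-2-en-4-yn-1-yl}phosphonium bromide | CC1=C(C#C/C(C)=C/C[P+](CCCC)(CCCC)CCCC)C(C)(C)C[C@H](OC(=O)C(C)(C)C)C1.[Br-] | intermediate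
9 | (E)-4,4-dimethoxybut-2-enal (fumaraldehyde mono(dimethyl acetal)) | COC(OC)/C=C/C=O | starting material
10 | isopropenylmagnesium bromide | CC(=C)[Mg]Br | starting material
11 | (4E)-6,6-dimethoxy-2-methylhexa-1,4-dien-3-ol (racemic) | COC(OC)/C=C/C(O)C(C)=C | intermediate
12 | trimethyl orthoacetate | CC(OC)(OC)OC | starting material
13 | (4E)-6,6-dimethoxy-3-(1-methoxyvinyloxy)-2-methylhexa-1,4-diene (ketene acetal) | C=C(OC)OC(/C=C/C(OC)OC)C(C)=C | intermediate (not isolated)
14 | methyl (4E,6E)-8,8-dimethoxy-4-methylocta-4,6-dienoate | COC(=O)CC/C(C)=C/C=C/C(OC)OC | intermediate (not isolated)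
15 | methyl (4E,6E)-4-methyl-8-oxoocta-4,6-dienoate | COC(=O)CC/C(C)=C/C=C/C=O | intermediate
16 | 2-(triphenylphosphoranylidene)propanal | CC(C=O)=P(c1ccccc1)(c1ccccc1)c1ccccc1 | starting material
17 | methyl (4E,6E,8E)-4,9-dimethyl-10-oxodeca-4,6,8-trienoate | COC(=O)CC/C(C)=C/C=C/C=C(\C)C=O | intermediate
18 | tributylphosphonium ylide derived from 8 | CC1=C(C#C/C(C)=C/C=P(CCCC)(CCCC)CCCC)C(C)(C)C[C@H](OC(=O)C(C)(C)C)C1 | intermediate (not isolated)
19 | methyl (4E,6E,8E,10E,12E)-4,9,13-trimethyl-15-[(4R)-2,6,6-trimethyl-4-(pivaloyloxy)cyclohex-1-en-1-yl]pentadeca-4,6,8,10,12-pentaen-14-ynoate | CC1=C(C#C/C(C)=C/C=C/C(C)=C/C=C/C=C(\C)CCC(=O)OC)C(C)(C)C[C@H](OC(=O)C(C)(C)C)C1 | intermediate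
20 | (4E,6E,8E,10E,12E)-15-[(4R)-4-hydroxy-2,6,6-trimethylcyclohex-1-en-1-yl]-4,9,13-trimethylpentadeca-4,6,8,10,12-pentaen-14-yn-1-ol | CC1=C(C#C/C(C)=C/C=C/C(C)=C/C=C/C=C(\C)CCCO)C(C)(C)C[C@H](O)C1 | target

## Step count and risks

Total steps: 9. Longest linear sequence: 6 (steps 1, 2, 3, 4, 8, 9); the side-chain branch is steps 5, 6, 7 and joins at step 8.

**Step 8 (C10=C11 Wittig).** The risk is an E/Z mixture at the new olefin and loss of E geometry at C12=C13, because the allylic ylide is conjugated to the enyne. The fallback reverses the polarity so that the carbanion sits on the triene fragment. It sets out from 6 and 17 and returns at 19. MnO2 (CH2Cl2, rt) oxidises 6 to the enynal (1R)-3,5,5-trimethyl-4-[(E)-3-methyl-5-oxopent-3-en-1-yn-1-yl]cyclohex-3-en-1-yl pivalate F1. NaBH4/CeCl3 (MeOH, 0 °C) reduces only the aldehyde of 17 to methyl (4E,6E,8E)-10-hydroxy-4,9-dimethyldeca-4,6,8-trienoate F2. PPh3·HBr (MeOH, rt) converts F2 to [(2E,4E,6E)-10-methoxy-2,7-dimethyl-10-oxodeca-2,4,6-trien-1-yl]triphenylphosphonium bromide F3. Wittig reaction of F3 with F1 (NaOMe, CH2Cl2/MeOH, then gentle warming to isomerise the hindered Z isomer) gives 19.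

**Step 3 (Sonogashira on the hindered tetrasubstituted triflate).** The risk is slow oxidative addition and alkyne homodimerisation. The fallback is acetylide addition and dehydration. It sets out from 2 (with 5) and returns at 6. The dianion of 5 (n-BuLi, 2 equiv, THF, −78 °C) adds to the ketone of 2 to give (1R,5R)-4-hydroxy-4-[(E)-5-hydroxy-3-methylpent-3-en-1-yn-1-yl]-3,3,5-trimethylcyclohexyl pivalate F4 (carbinol epimers). Ac2O/pyridine (0 °C) acetylates only the primary alcohol to give (1R,5R)-4-[(E)-5-acetoxy-3-methylpent-3-en-1-yn-1-yl]-4-hydroxy-3,3,5-trimethylcyclohexyl pivalate F5. POCl3/pyridine (50 °C) dehydrates the tertiary alcohol toward its only β-hydrogen to give (1R)-4-[(E)-5-acetoxy-3-methylpent-3-en-1-yn-1-yl]-3,5,5-trimethylcyclohex-3-en-1-yl pivalate F6. K2CO3 in MeOH (0 °C) removes the acetate but not the pivalate and gives 6.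

**Step 6 (Johnson–Claisen and acetal hydrolysis).** The risk is rearrangement through the other allyl unit and acid-promoted loss of the bis-allylic alcohol or acetal at 110 °C. The fallback is a base-mediated Ireland–Claisen rearrangement at low temperature. It sets out from 11 and returns at 14, which is hydrolysed to 15 as in step 6. Ac2O/pyridine/DMAP gives (4E)-6,6-dimethoxy-2-methylhexa-1,4-dien-3-yl acetate F7. LDA then TMSCl (THF, −78 °C → rt) and mild aqueous work-up give, by [3,3] shift of the silyl ketene acetal, (4E,6E)-8,8-dimethoxy-4-methylocta-4,6-dienoic acid F8. MeI/K2CO3 (DMF, rt) esterifies F8 to 14.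

## Further compounds

F1 | step 8 | (1R)-3,5,5-trimethyl-4-[(E)-3-methyl-5-oxopent-3-en-1-yn-1-yl]cyclohex-3-en-1-yl pivalate | CC1=C(C#C/C(C)=C/C=O)C(C)(C)C[C@H](OC(=O)C(C)(C)C)C1
F2 | step 8 | methyl (4E,6E,8E)-10-hydroxy-4,9-dimethyldeca-4,6,8-trienoate | COC(=O)CC/C(C)=C/C=C/C=C(\C)CO
F3 | step 8 | [(2E,4E,6E)-10-methoxy-2,7-dimethyl-10-oxodeca-2,4,6-trien-1-yl]triphenylphosphonium bromide | COC(=O)CC/C(C)=C/C=C/C=C(\C)C[P+](c1ccccc1)(c1ccccc1)c1ccccc1.[Br-]
F4 | step 3 | (1R,5R)-4-hydroxy-4-[(E)-5-hydroxy-3-methylpent-3-en-1-yn-1-yl]-3,3,5-trimethylcyclohexyl pivalate (carbinol epimers) | OC1(C#C/C(C)=C/CO)C(C)(C)C[C@H](OC(=O)C(C)(C)C)C[C@H]1C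
F5 | step 3 | (1R,5R)-4-[(E)-5-acetoxy-3-methylpent-3-en-1-yn-1-yl]-4-hydroxy-3,3,5-trimethylcyclohexyl pivalate (carbinol epimers) | OC1(C#C/C(C)=C/COC(C)=O)C(C)(C)C[C@H](OC(=O)C(C)(C)C)C[C@H]1C
F6 | step 3 | (1R)-4-[(E)-5-acetoxy-3-methylpent-3-en-1-yn-1-yl]-3,5,5-trimethylcyclohex-3-en-1-yl pivalate | CC1=C(C#C/C(C)=C/COC(C)=O)C(C)(C)C[C@H](OC(=O)C(C)(C)C)C1
F7 | step 6 | (4E)-6,6-dimethoxy-2-methylhexa-1,4-dien-3-yl acetate (racemic) | COC(OC)/C=C/C(OC(C)=O)C(C)=C
F8 | step 6 | (4E,6E)-8,8-dimethoxy-4-methylocta-4,6-dienoic acid | COC(OC)/C=C/C=C(\C)CCC(O)=O
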